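**Retrosynthetic overview** (drimane numbering: ring A = C1–C5 and C10, ring B = C5–C10, C11 = the OCH2 carbon, C3 = the carbinol carbon)
- Last disconnections: the aryl ether O–C11 (Mitsunobu reaction with scopoletin) and the C3 carbinol (from the 3-ketone).
- Ring A is formed second: C1=C2 by intramolecular aldol condensation of a formyl group on C10 (C1) with a methyl ketone on C4 (C2, C3), then saturation of C1=C2.
- Ring B is formed first: a catalytic enantioselective Diels–Alder reaction makes C5–C6 and C9–C10 at once from the (E)-diene C6=C7–C8(Me)=C9–C11 and the (E)-enal O=C1–C10(Me)=C5–C4(Me)2–C3(=O)–C2.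
- Enabling feature: ring B is a cyclohexene whose C7=C8 double bond lies opposite the ring-fusion bond C5–C10 (a Diels–Alder retron). C10 is quaternary and carries C1, which serves as the activating formyl group before it is absorbed into ring A as a CH2 group. The trans H5/Me10 relation and the position of C11 anti to Me10 map onto an (E)-enal, an (E)-diene and a formyl-endo transition state.
- Each cycloaddition partner is made in two steps from commercial materials.

Key step: step 5

Remark: the catalyst enantiomer in step 5 is chosen from the usual pre-transition-state model for 2-substituted enals bound to a protonated oxazaborolidine (formyl C–H···O contact, s-trans enal, one C-phenyl group covering the rear face).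

**Step 1**
Reactants: 1 4-(2-methylprop-1-en-1-yl)morpholine; 2 acetyl chloride
Product: 4 2,2-dimethyl-3-oxobutanal, via C-acyliminium chloride 3 (not isolated)
Conditions: Et2O, 0 °C → reflux; then H2O, rt
Reagents that add atoms: water, O
Why: Stork enamine acylation: the β,β-disubstituted enamine is C-acylated to a non-enolisable iminium salt that cannot react twice, and water hydrolyses it to the β-keto aldehyde with the quaternary carbon (later C4) in place.

**Step 2**
Reactants: 4 2,2-dimethyl-3-oxobutanal; 5 2-(triphenyl-λ5-phosphanylidene)propanal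
Product: 6 (2E)-2,4,4-trimethyl-5-oxohex-2-enal
Conditions: toluene, 100 °C
Reagents that add atoms: none
Why: Wittig olefination with a stabilised formyl ylide should attack only the aldehyde (the ketone is flanked by a quaternary carbon) and give the (E)-trisubstituted enal, whose geometry later fixes the trans ring fusion.

**Step 3**
Reactants: 7 (2E)-3-methylpent-2-en-4-yn-1-ol
Product: 8 tert-butyl{[(2E)-3-methylpent-2-en-4-yn-1-yl]oxy}diphenylsilane
Conditions: TBDPSCl, imidazole, DMF, 0 °C → rt
Reagents that add atoms: tert-butyl(chloro)diphenylsilane (TBDPSCl), CC(C)(C)[Si](Cl)(c1ccccc1)c1ccccc1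
Why: Silylation of a primary allylic alcohol; the acid-stable silyl ether keeps the hydroxyl group away from the Lewis acid of step 5 and should survive steps 6–8.

**Step 4**
Reactants: 8 tert-butyl{[(2E)-3-methylpent-2-en-4-yn-1-yl]oxy}diphenylsilane
Product: 9 tert-butyl{[(2E)-3-methylpenta-2,4-dien-1-yl]oxy}diphenylsilane
Conditions: H2 (1 atm), Pd/CaCO3 poisoned with Pb(OAc)2, quinoline, hexane/EtOAc, rt
Reagents that add atoms: none
Why: Partial hydrogenation of the terminal alkyne on lead-poisoned palladium should stop at the vinyl group and leave the trisubstituted (E)-double bond untouched, giving the (E)-diene.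

**Step 5**
Reactants: 9 tert-butyl{[(2E)-3-methylpenta-2,4-dien-1-yl]oxy}diphenylsilane; 6 (2E)-2,4,4-trimethyl-5-oxohex-2-enal
Product: 10 (1R,2S,6S)-2-{[(tert-butyldiphenylsilyl)oxy]methyl}-1,3-dimethyl-6-(2-methyl-3-oxobutan-2-yl)cyclohex-3-ene-1-carbaldehyde
Conditions: (R)-1-(2-methylphenyl)-3,3-diphenyltetrahydro-1H,3H-pyrrolo[1,2-c][1,3,2]oxazaborole (20 mol %), HN(SO2CF3)2 (18 mol %), 9 (1.5 equiv), CH2Cl2, −78 → −20 °C
Reagents that add atoms: none
Why: The protonated oxazaborolidine binds the formyl oxygen of 6 and lowers its LUMO, so that diene 9 should add in a concerted but asynchronous Diels–Alder reaction in which the C5–C6 bond (unsubstituted diene terminus to the β-carbon) runs ahead of the C9–C10 bond to the α-carbon. The closest known reaction type is the enantioselective Diels–Alder reaction of (E)-2-methylalk-2-enals with open-chain 1,3-dienes under cationic oxazaborolidine catalysis, and Lewis-acid-promoted cycloadditions to 4,4-dimethylcyclohex-2-enones show that a β-carbon next to a quaternary carbon can still react. Ring B closes as a six-membered carbocycle by intermolecular suprafacial [4+2] addition of C6=C7–C8=C9 across C5=C10, which leaves the C7=C8 double bond where the target has it. The trans relation of H5 and the C10 methyl follows stereospecifically from the E geometry of 6; the cis relation of C11 and the formyl carbon (C11 anti to the C10 methyl) follows from the E geometry of 9 and the formyl-endo transition state; the absolute configuration (10R, 9S, 5S in drimane numbering) comes from the catalyst, whose C-phenyl group covers one face of the bound enal so that the diene should add to the Si face of the α-carbon. The step needs "ortho" regiochemistry, endo selectivity and activation of the aldehyde over the ketone: the first is secured by the terminal CH2OSi substituent of the diene and because only the unsubstituted terminus C6 can reach the hindered C5, the second by the tert-alkyl group trans to the formyl group, which would collide with the diene in the exo arrangement, and the third by the greater basicity and accessibility of the aldehyde.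

**Step 6**
Reactants: 10 (1R,2S,6S)-2-{[(tert-butyldiphenylsilyl)oxy]methyl}-1,3-dimethyl-6-(2-methyl-3-oxobutan-2-yl)cyclohex-3-ene-1-carbaldehyde
Product: 12 (4aR,5S,8aS)-5-{[(tert-butyldiphenylsilyl)oxy]methyl}-1,1,4a,6-tetramethyl-4a,5,8,8a-tetrahydronaphthalen-2(1H)-one, via aldol adduct 11 (not isolated)
Conditions: KOH (0.5 equiv), MeOH/THF, rt → 50 °C
Reagents that add atoms: none
Why: Intramolecular aldol condensation: only the methyl group of the ketone is enolisable (C4 and C10 are quaternary), its enolate attacks the non-enolisable formyl group on the trans neighbour to close ring A, and the aldol loses water (E1cB) to the enone; no stereocentre is touched, so the trans fusion from step 5 is kept.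

**Step 7**
Reactants: 12 (4aR,5S,8aS)-5-{[(tert-butyldiphenylsilyl)oxy]methyl}-1,1,4a,6-tetramethyl-4a,5,8,8a-tetrahydronaphthalen-2(1H)-one
Product: 13 (4aR,5S,8aS)-5-{[(tert-butyldiphenylsilyl)oxy]methyl}-1,1,4a,6-tetramethyl-3,4,4a,5,8,8a-hexahydronaphthalen-2(1H)-one
Conditions: H2 (1 atm), 10% Pd on carbon, EtOAc, rt, stopped after one equivalent
Reagents that add atoms: none
Why: Chemoselective catalytic hydrogenation: the cis-disubstituted, conjugated C1=C2 bond should be reduced much faster than the trisubstituted C7=C8 bond of ring B, and no stereocentre is formed.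

**Step 8**
Reactants: 13 (4aR,5S,8aS)-5-{[(tert-butyldiphenylsilyl)oxy]methyl}-1,1,4a,6-tetramethyl-3,4,4a,5,8,8a-hexahydronaphthalen-2(1H)-one
Product: 14 (2S,4aR,5S,8aS)-5-{[(tert-butyldiphenylsilyl)oxy]methyl}-1,1,4a,6-tetramethyl-1,2,3,4,4a,5,8,8a-octahydronaphthalen-2-ol
Conditions: LiBH(s-Bu)3 (L-Selectride), THF, −78 → 0 °C; then H2O
Reagents that add atoms: none
Why: Diastereoselective ketone reduction: the bulky trialkylborohydride should approach the chair cyclohexanone along the equatorial trajectory, avoiding the syn-axial C1–H and C5–H bonds, and so place the new hydroxyl axial (3S, cis to H5), as is usual for 4,4-dimethyl-3-oxo trans-decalins.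

**Step 9**
Reactants: 14 (2S,4aR,5S,8aS)-5-{[(tert-butyldiphenylsilyl)oxy]methyl}-1,1,4a,6-tetramethyl-1,2,3,4,4a,5,8,8a-octahydronaphthalen-2-ol
Product: 15 (2S,4aR,5S,8aS)-5-(hydroxymethyl)-1,1,4a,6-tetramethyl-1,2,3,4,4a,5,8,8a-octahydronaphthalen-2-ol
Conditions: Bu4NF, THF, rt
Reagents that add atoms: none
Why: Fluoride-induced desilylation, driven by the strong Si–F bond, should free the primary hydroxyl group without affecting the alkene or the secondary alcohol.

**Step 10**
Reactants: 15 (2S,4aR,5S,8aS)-5-(hydroxymethyl)-1,1,4a,6-tetramethyl-1,2,3,4,4a,5,8,8a-octahydronaphthalen-2-ol; 16 scopoletin (7-hydroxy-6-methoxy-2H-chromen-2-one)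
Product: 17 7-{[(1S,4aS,6S,8aR)-6-hydroxy-2,5,5,8a-tetramethyl-1,4,4a,5,6,7,8,8a-octahydronaphthalen-1-yl]methoxy}-6-methoxy-2H-chromen-2-one
Conditions: PPh3, diisopropyl azodicarboxylate, THF, 0 °C → rt
Reagents that add atoms: none
Why: Mitsunobu etherification: the acidic 7-OH of scopoletin should displace the oxyphosphonium group of the primary C11 hydroxyl, while the axial, neopentyl-type C3 hydroxyl reacts far more slowly; substitution occurs at a CH2 group, so no stereocentre is affected.

**Compound list**
1 | 4-(2-methylprop-1-en-1-yl)morpholine | CC(C)=CN1CCOCC1 | starting material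
2 | acetyl chloride | CC(=O)Cl | starting material
3 | 4-(2,2-dimethyl-3-oxobutylidene)morpholin-4-ium chloride (not isolated) | CC(=O)C(C)(C)C=[N+]1CCOCC1.[Cl-] | intermediate
4 | 2,2-dimethyl-3-oxobutanal | CC(=O)C(C)(C)C=O | intermediate
5 | 2-(triphenyl-λ5-phosphanylidene)propanal | CC(C=O)=P(c1ccccc1)(c1ccccc1)c1ccccc1 | starting material
6 | (2E)-2,4,4-trimethyl-5-oxohex-2-enal | CC(=O)C(C)(C)/C=C(\C)C=O | intermediate
7 | (2E)-3-methylpent-2-en-4-yn-1-ol | C#C/C(C)=C/CO | starting material
8 | tert-butyl{[(2E)-3-methylpent-2-en-4-yn-1-yl]oxy}diphenylsilane | C#C/C(C)=C/CO[Si](c1ccccc1)(c1ccccc1)C(C)(C)C | intermediate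
9 | tert-butyl{[(2E)-3-methylpenta-2,4-dien-1-yl]oxy}diphenylsilane | C=C/C(C)=C/CO[Si](c1ccccc1)(c1ccccc1)C(C)(C)C | intermediate
10 | (1R,2S,6S)-2-{[(tert-butyldiphenylsilyl)oxy]methyl}-1,3-dimethyl-6-(2-methyl-3-oxobutan-2-yl)cyclohex-3-ene-1-carbaldehyde | CC(C)(C)[Si](c1ccccc1)(c1ccccc1)OC[C@H]1C(C)=CC[C@H](C(C)(C)C(C)=O)[C@]1(C=O)C | intermediate
11 | (4aR,5S,8aS)-5-{[(tert-butyldiphenylsilyl)oxy]methyl}-4-hydroxy-1,1,4a,6-tetramethyl-3,4,4a,5,8,8a-hexahydronaphthalen-2(1H)-one, C4 epimers (not isolated) | CC(C)(C)[Si](c1ccccc1)(c1ccccc1)OC[C@H]1C(C)=CC[C@@H]2C(C)(C)C(=O)CC(O)[C@]21C | intermediate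
12 | (4aR,5S,8aS)-5-{[(tert-butyldiphenylsilyl)oxy]methyl}-1,1,4a,6-tetramethyl-4a,5,8,8a-tetrahydronaphthalen-2(1H)-one | CC(C)(C)[Si](c1ccccc1)(c1ccccc1)OC[C@H]1C(C)=CC[C@@H]2C(C)(C)C(=O)C=C[C@]21C | intermediate
13 | (4aR,5S,8aS)-5-{[(tert-butyldiphenylsilyl)oxy]methyl}-1,1,4a,6-tetramethyl-3,4,4a,5,8,8a-hexahydronaphthalen-2(1H)-one | CC(C)(C)[Si](c1ccccc1)(c1ccccc1)OC[C@H]1C(C)=CC[C@@H]2C(C)(C)C(=O)CC[C@]21C | intermediate
14 | (2S,4aR,5S,8aS)-5-{[(tert-butyldiphenylsilyl)oxy]methyl}-1,1,4a,6-tetramethyl-1,2,3,4,4a,5,8,8a-octahydronaphthalen-2-ol | CC(C)(C)[Si](c1ccccc1)(c1ccccc1)OC[C@H]1C(C)=CC[C@@H]2C(C)(C)[C@@H](O)CC[C@]21C | intermediate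
15 | (2S,4aR,5S,8aS)-5-(hydroxymethyl)-1,1,4a,6-tetramethyl-1,2,3,4,4a,5,8,8a-octahydronaphthalen-2-ol | OC[C@H]1C(C)=CC[C@@H]2C(C)(C)[C@@H](O)CC[C@]21C | intermediate
16 | scopoletin (7-hydroxy-6-methoxy-2H-chromen-2-one) | COc1cc2ccc(=O)oc2cc1O | starting material
17 | 7-{[(1S,4aS,6S,8aR)-6-hydroxy-2,5,5,8a-tetramethyl-1,4,4a,5,6,7,8,8a-octahydronaphthalen-1-yl]methoxy}-6-methoxy-2H-chromen-2-one | COc1cc2ccc(=O)oc2cc1OC[C@H]1C(C)=CC[C@@H]2C(C)(C)[C@@H](O)CC[C@]21C | target

**Step count**
Total steps: 10. Longest linear sequence: 8 steps (steps 1, 2, 5–10, or equally steps 3–10).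

**Steps most likely to fail**

Step 5 (cycloaddition). The β-carbon of 6 is neopentyl, so turnover may be too slow and acid-induced oligomerisation of the diene may win; regiochemistry, endo selectivity or facial selectivity may also erode. The fallback postpones the quaternary C4 and sets out from diene 9 and ylide 5. Commercial ethyl (2-methyl-1,3-dioxolan-2-yl)acetate would be reduced with i-Bu2AlH (CH2Cl2, −78 °C) to (2-methyl-1,3-dioxolan-2-yl)acetaldehyde F1. Wittig olefination with 5 would give (2E)-2-methyl-4-(2-methyl-1,3-dioxolan-2-yl)but-2-enal F2, whose β-carbon carries only a CH2 group. The same catalysed Diels–Alder reaction with 9 would give the cyclohexene carbaldehyde F3. Pyridinium p-toluenesulfonate in acetone/H2O would remove the dioxolane to the keto aldehyde F4 (not isolated), which would close under the conditions of step 6 to the C4-unsubstituted enone F5. Two successive kinetic α′-methylations (LiN(i-Pr)2, MeI, THF, −78 °C), through the monomethyl enone F6, would install the geminal methyl groups; C4 is the only enolisable position because C10 is quaternary. The fallback comes back to the route at enone 12.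

Step 10 (etherification). Substitution at the β-branched, axial primary carbinol may be slow, so that elimination or alkylation of the reduced azodicarboxylate competes. The fallback sets out from diol 15 and scopoletin 16 and separates activation from displacement. Selective mesylation of the primary hydroxyl (MsCl, Et3N, CH2Cl2, −20 °C) would give [(1S,4aS,6S,8aR)-6-hydroxy-2,5,5,8a-tetramethyl-1,4,4a,5,6,7,8,8a-octahydronaphthalen-1-yl]methyl methanesulfonate F7. Its displacement by the caesium phenoxide of 16 (Cs2CO3, DMF, 60 °C) would come back to the route at target 17.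

Step 7 (enone saturation). Hydrogenation may also saturate the ring B double bond or shift it towards C8=C9. The fallback sets out from enone 12 and replaces hydrogen addition on a metal surface by conjugate hydride delivery with [(Ph3P)CuH]6 (toluene, H2O as proton source, rt), which does not touch isolated alkenes. It comes back to the route at ketone 13 and makes no further compound (F0).

**Further compounds**
F1 | step 5 | (2-methyl-1,3-dioxolan-2-yl)acetaldehyde | CC1(CC=O)OCCO1
F2 | step 5 | (2E)-2-methyl-4-(2-methyl-1,3-dioxolan-2-yl)but-2-enal | CC1(C/C=C(\C)C=O)OCCO1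
F3 | step 5 | (1R,2S,6R)-2-{[(tert-butyldiphenylsilyl)oxy]methyl}-1,3-dimethyl-6-[(2-methyl-1,3-dioxolan-2-yl)methyl]cyclohex-3-ene-1-carbaldehyde | CC(C)(C)[Si](c1ccccc1)(c1ccccc1)OC[C@H]1C(C)=CC[C@H](CC2(C)OCCO2)[C@]1(C=O)C
F4 | step 5 | (1R,2S,6R)-2-{[(tert-butyldiphenylsilyl)oxy]methyl}-1,3-dimethyl-6-(2-oxopropyl)cyclohex-3-ene-1-carbaldehyde | CC(C)(C)[Si](c1ccccc1)(c1ccccc1)OC[C@H]1C(C)=CC[C@H](CC(C)=O)[C@]1(C=O)C
F5 | step 5 | (4aS,5S,8aR)-5-{[(tert-butyldiphenylsilyl)oxy]methyl}-4a,6-dimethyl-4a,5,8,8a-tetrahydronaphthalen-2(1H)-one | CC(C)(C)[Si](c1ccccc1)(c1ccccc1)OC[C@H]1C(C)=CC[C@@H]2CC(=O)C=C[C@]21C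
F6 | step 5 | (4aR,5S,8aR)-5-{[(tert-butyldiphenylsilyl)oxy]methyl}-1,4a,6-trimethyl-4a,5,8,8a-tetrahydronaphthalen-2(1H)-one, C1 epimers | CC(C)(C)[Si](c1ccccc1)(c1ccccc1)OC[C@H]1C(C)=CC[C@@H]2C(C)C(=O)C=C[C@]21C
F7 | step 10 | [(1S,4aS,6S,8aR)-6-hydroxy-2,5,5,8a-tetramethyl-1,4,4a,5,6,7,8,8a-octahydronaphthalen-1-yl]methyl methanesulfonate | CS(=O)(=O)OC[C@H]1C(C)=CC[C@@H]2C(C)(C)[C@@H](O)CC[C@]21C
F0 | step 7 | none | none
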